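The target is cut at the bond between quaternary C9b and aromatic C9a (dibenzofuran numbering), which reveals a linear N1,N8-bis(4-hydroxycinnamoyl)spermidine. The feature exploited is that C9b is the para carbon of one 4-hydroxycinnamoyl ring and C9a the carbon ortho to oxygen of the other. One anodic dearomatizing phenol–arene coupling therefore forges C9b–C9a, creates the quaternary carbon as a 4-aryl-4-vinylcyclohexa-2,5-dienone and closes the 20-membered lactam ring. Its precursor is the N4-Boc spermidine diamide with a free phenol on the N8 (butyl-end) cinnamoyl and a TIPS ether on the N1 (propyl-end) cinnamoyl. Ether closure at C4a, deracemization and enone reduction complete the tricycle.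

Key step: step 7

Remarks
- Locants: dibenzofuran numbering for the tricycle (C9b quaternary, C9a and C5a aromatic, C4a O-methine, C3 ketone, C8 the aromatic carbon bearing the acrylamide); spermidine N1 = propyl-end, N4 = central, N8 = butyl-end nitrogen. The target is (4aR,9bS), with the C9b acrylamide on N8 and the C8 acrylamide on N1; the macrocycle counts 20 atoms.
- Resolving agent: which antipode of di-p-toluoyltartaric acid gives the less soluble salt of the (4aR,9bS) base cannot be predicted; the one that does so in a salt screen is used as acid 17.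
- Design note: the phenol stays free only on the ring that must become the dienone. The other oxygen carries a fluoride-labile silyl group so that the dienone never meets acid (no dienone–phenol rearrangement); Boc is removed only after the ether ring is closed. TIPS is preferred to a smaller silyl group because it must survive hot pyridine/ethanol in step 5.

Step 1
Reactants: 1 (E)-4-hydroxycinnamic acid; 2 triisopropylsilyl chloride
Product: 4 (E)-3-[4-(triisopropylsilyloxy)phenyl]acrylic acid, via bis-silylated ester 3 (not isolated)
Conditions: TIPSCl (2.3 equiv), imidazole, DMF, rt; then AcOH, THF/H2O, rt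
Reagents that add atoms: triisopropylsilyl chloride (2), CC(C)[Si](Cl)(C(C)C)C(C)C
Why: Imidazole-promoted O-silylation of both hydroxyl groups followed by selective hydrolysis of the silyl ester, which is far more labile to aqueous acid than the hindered aryl silyl ether.

Step 2
Reactants: 5 spermidine; 6 formaldehyde
Product: 7 4-(tetrahydropyrimidin-1(2H)-yl)butan-1-amine
Conditions: 37% aq. CH2O (1.0 equiv), H2O, 0 °C → rt
Reagents that add atoms: formaldehyde (6), C=O
Why: Aminal formation: the 1,3-diamine end (N1/N4) condenses to the six-membered hexahydropyrimidine in preference to a seven-membered aminal of the 1,4-diamine end, so only the N8 primary amine stays free.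

Step 3
Reactants: 7 4-(tetrahydropyrimidin-1(2H)-yl)butan-1-amine; 1 (E)-4-hydroxycinnamic acid
Product: 8 (E)-3-(4-hydroxyphenyl)-N-[4-(tetrahydropyrimidin-1(2H)-yl)butyl]acrylamide
Conditions: 1 (1.0 equiv), EDC·HCl, HOBt, DMF, −10 °C → rt
Reagents that add atoms: none
Why: Carbodiimide/HOBt amide coupling in which the unhindered primary amine should react far faster than the less basic, hindered aminal NH, while the phenol is not acylated in the absence of a strong base.

Step 4
Reactants: 8 (E)-3-(4-hydroxyphenyl)-N-[4-(tetrahydropyrimidin-1(2H)-yl)butyl]acrylamide; 4 (E)-3-[4-(triisopropylsilyloxy)phenyl]acrylic acid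
Product: 9 (E)-3-(4-hydroxyphenyl)-N-[4-(3-{(E)-3-[4-(triisopropylsilyloxy)phenyl]acryloyl}tetrahydropyrimidin-1(2H)-yl)butyl]acrylamide
Conditions: 4 (1.1 equiv), EDC·HCl, HOBt, N-methylmorpholine, CH2Cl2/DMF, 0 °C → rt
Reagents that add atoms: none
Why: Carbodiimide/HOBt amide coupling at the only N–H amine left, the aminal nitrogen that will become N1, so no primary-versus-secondary amine selectivity is needed and the much less nucleophilic phenol should stay free.

Step 5
Reactants: 9 the N1-acyl aminal diamide
Product: 10 N8-[(E)-4-hydroxycinnamoyl]-N1-[(E)-4-(triisopropylsilyloxy)cinnamoyl]spermidine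
Conditions: malonic acid (3 equiv), pyridine, EtOH, reflux
Reagents that add atoms: none
Why: Knoevenagel–Doebner removal of the N,N'-methylene bridge: the aminal ionizes reversibly and malonic acid traps the CH2 unit irreversibly, a known way to open N-acyl hexahydropyrimidines of spermidine; amides, phenol and the aryl TIPS ether tolerate it.

Step 6
Reactants: 10 the N1,N8-diacyl spermidine; 11 di-tert-butyl dicarbonate
Product: 12 N4-Boc-N8-[(E)-4-hydroxycinnamoyl]-N1-[(E)-4-(triisopropylsilyloxy)cinnamoyl]spermidine
Conditions: Boc2O (1.05 equiv), NaHCO3, THF/H2O, 0 °C → rt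
Reagents that add atoms: di-tert-butyl dicarbonate (11), CC(C)(C)OC(=O)OC(=O)OC(C)(C)C
Why: N-tert-butoxycarbonylation of the single basic amine; without an acyl-transfer catalyst the phenol and the amide nitrogens should not react.

Step 7
Reactants: 12 the linear N4-Boc precursor (free phenol on the N8 arm, OTIPS on the N1 arm)
Product: 13 macrocyclic 4-aryl-4-vinylcyclohexa-2,5-dienone (20-membered ring, N4-Boc, OTIPS ortho to the new aryl–C bond)
Conditions: undivided cell, boron-doped diamond anode, Pt cathode, Bu4NPF6 (0.05 M), 2,6-lutidine (2 equiv), (CF3)2CHOH, 12 added slowly to ≤1 mM, 0.5 mA cm−2, 2.1 F mol−1, 0 °C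
Reagents that add atoms: none
Why: Proposed new method: proton-coupled two-electron oxidation at the anode should convert the only free phenol of 12 into a phenoxenium ion stabilized by the fluorinated alcohol (the aryl silyl ether, the enamide π systems and the carbamate should be oxidized only at clearly higher potential), the carbon ortho to OSi of the other ring (future C9a) then attacks the para carbon that carries the acrylamide chain (future C9b), and loss of the arene proton gives dienone 13 while protons are reduced to H2 at the cathode. The closest known reaction type is the intramolecular anodic or hypervalent-iodine-mediated para–ortho phenol–arene coupling that gives the fused cyclohexadienones of narwedine-type and morphinandienone-type syntheses; new here are the ring size, the purely amide-based tether and the acrylamide-substituted, electron-poorer rings. The single ring formed is the 20-membered macrolactam, closed by a Friedel–Crafts-type C-arylation in which the attacked para carbon keeps its π system outside the new ring (exo mode, meta-cyclophane topology), and slow addition at high dilution should favour the unimolecular path over radical dimerization. No stereocentre arises, because C9b carries two identical enone arms and is only prochiral. The step needs chemoselective oxidation of one of two cinnamoyl rings, which the free-phenol/silyl-ether difference secures, and site selectivity for the para ring carbon over the ortho carbons and the side-chain carbon alpha to the amide, for which the substrate offers only the lower cation character of the carbonyl-flanked alpha carbon, the equivalence of the two attacking ortho carbons and the reach of the tether. This site selectivity, together with the modest nucleophilicity of the acceptor-substituted silyloxyarene, is the risk the route accepts.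

Step 8
Reactants: 13 the macrocyclic dienone
Product: 15 racemic cis-fused N4-Boc enone macrocycle (4aR*,9bS*; O–C4a closed; C1=C2–C3=O retained), via phenolic dienone 14 (not isolated)
Conditions: TBAF (1.2 equiv), AcOH (1.2 equiv), THF, 0 °C → rt
Reagents that add atoms: none
Why: Fluoride-mediated Si–O cleavage frees the phenol, which should add at once by 5-exo-trig oxa-Michael reaction to one of the two enantiotopic enone arms; the short tether forces the cis fusion (C4a–H and the C9b vinyl arm cis) and, with no chiral influence, both arms react equally, so 15 is racemic.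

Step 9
Reactants: 15 the racemic N4-Boc enone
Product: 16 racemic cis-fused amino enone macrocycle (N4–H)
Conditions: TFA/CH2Cl2 (1:4), 0 °C; aq. NaHCO3 work-up, used promptly
Reagents that add atoms: none
Why: Acidolytic carbamate cleavage (loss of the tert-butyl cation, then decarboxylation), to which the aryl ether, the enone and the amides are stable.

Step 10
Reactants: 16 the racemic amino enone; 17 O,O'-di-p-toluoyltartaric acid
Product: 18 1:1 salt of the (4aR,9bS)-amino enone with 17
Conditions: 17 (0.95 equiv, enantiomer chosen to crystallize with the (4aR,9bS) base), EtOH, 70 °C, then slow cooling to 20 °C with seeding and ageing of the slurry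
Reagents that add atoms: O,O'-di-p-toluoyltartaric acid (17), Cc1ccc(cc1)C(=O)OC(C(O)=O)C(OC(=O)c1ccc(C)cc1)C(O)=O
Why: Crystallization-induced diastereomer transformation (dynamic diastereomeric salt resolution), a process type established for narwedine-like 4a-aryloxy enones: the small free-base fraction equilibrates the enantiomers in solution by retro-oxa-Michael opening to the achiral dienone phenol and reclosure while the less soluble diastereomeric salt crystallizes, so the salt lattice selects C9b and C4a together, the two being tied by the cis fusion.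

Step 11
Reactants: 18 the diastereomerically pure salt
Product: 20 target (4aR,9bS)-ketone, via free-base enone 19 (not isolated)
Conditions: aq. NaHCO3/CH2Cl2, 0 °C, organic phase dried and used at once; [(Ph3P)CuH]6 (0.4 equiv), THF/toluene, H2O (3 equiv), 0 °C → rt
Reagents that add atoms: none
Why: After a brief cold bicarbonate partition, copper hydride conjugate reduction (Stryker type) should deliver hydride to C1 and a proton to C2 of the enone without touching the conjugated amides or the resulting ketone; the stereocentres are not involved and become fixed, because retro-addition could now only return the oxygen to the same carbon.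

Compound list
1 | (E)-4-hydroxycinnamic acid | OC(=O)/C=C/c1ccc(O)cc1 | starting material
2 | triisopropylsilyl chloride | CC(C)[Si](Cl)(C(C)C)C(C)C | starting material
3 | triisopropylsilyl (E)-3-[4-(triisopropylsilyloxy)phenyl]acrylate | CC(C)[Si](OC(=O)/C=C/c1ccc(O[Si](C(C)C)(C(C)C)C(C)C)cc1)(C(C)C)C(C)C | intermediate (not isolated)
4 | (E)-3-[4-(triisopropylsilyloxy)phenyl]acrylic acid | OC(=O)/C=C/c1ccc(O[Si](C(C)C)(C(C)C)C(C)C)cc1 | intermediate
5 | spermidine | NCCCCNCCCN | starting material
6 | formaldehyde | C=O | starting material
7 | 4-(tetrahydropyrimidin-1(2H)-yl)butan-1-amine | NCCCCN1CCCNC1 | intermediate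
8 | (E)-3-(4-hydroxyphenyl)-N-[4-(tetrahydropyrimidin-1(2H)-yl)butyl]acrylamide | Oc1ccc(/C=C/C(=O)NCCCCN2CCCNC2)cc1 | intermediate
9 | (E)-3-(4-hydroxyphenyl)-N-[4-(3-{(E)-3-[4-(triisopropylsilyloxy)phenyl]acryloyl}tetrahydropyrimidin-1(2H)-yl)butyl]acrylamide | Oc1ccc(/C=C/C(=O)NCCCCN2CCCN(C2)C(=O)/C=C/c2ccc(O[Si](C(C)C)(C(C)C)C(C)C)cc2)cc1 | intermediate
10 | N8-[(E)-4-hydroxycinnamoyl]-N1-[(E)-4-(triisopropylsilyloxy)cinnamoyl]spermidine | Oc1ccc(/C=C/C(=O)NCCCCNCCCNC(=O)/C=C/c2ccc(O[Si](C(C)C)(C(C)C)C(C)C)cc2)cc1 | intermediate
11 | di-tert-butyl dicarbonate | CC(C)(C)OC(=O)OC(=O)OC(C)(C)C | starting material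
12 | N4-Boc-N8-[(E)-4-hydroxycinnamoyl]-N1-[(E)-4-(triisopropylsilyloxy)cinnamoyl]spermidine (key-step precursor) | Oc1ccc(/C=C/C(=O)NCCCCN(C(=O)OC(C)(C)C)CCCNC(=O)/C=C/c2ccc(O[Si](C(C)C)(C(C)C)C(C)C)cc2)cc1 | intermediate
13 | macrocyclic cyclohexa-2,5-dienone: C4 of the dienone (future C9b) bears the (E)-CH=CH–CO–N8 arm and the aryl ring, bonded through the carbon ortho to OTIPS (future C9a), whose (E)-acrylamide on N1 is para to OTIPS; N4-Boc; 20-membered ring; achiral | O=C1C=CC2(C=C1)/C=C/C(=O)NCCCCN(C(=O)OC(C)(C)C)CCCNC(=O)/C=C/c1ccc(O[Si](C(C)C)(C(C)C)C(C)C)c2c1 | intermediate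
14 | phenol of 13 (OTIPS replaced by OH) | O=C1C=CC2(C=C1)/C=C/C(=O)NCCCCN(C(=O)OC(C)(C)C)CCCNC(=O)/C=C/c1ccc(O)c2c1 | intermediate (not isolated)
15 | racemic cis-(4aR*,9bS*) N4-Boc enone macrocycle (3-oxo-3,4,4a,9b-tetrahydrodibenzofuran core, C1=C2); racemate, SMILES shows the (4aR,9bS) half | O=C1C=C[C@]23/C=C/C(=O)NCCCCN(C(=O)OC(C)(C)C)CCCNC(=O)/C=C/c4ccc(c2c4)O[C@@H]3C1 | intermediate
16 | racemic cis-(4aR*,9bS*) amino enone macrocycle (15 without Boc); racemate, SMILES shows the (4aR,9bS) half | O=C1C=C[C@]23/C=C/C(=O)NCCCCNCCCNC(=O)/C=C/c4ccc(c2c4)O[C@@H]3C1 | intermediate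
17 | O,O'-di-p-toluoyltartaric acid (one enantiomer; tartrate stereocentres left unspecified in the SMILES of 17 and 18) | Cc1ccc(cc1)C(=O)OC(C(O)=O)C(OC(=O)c1ccc(C)cc1)C(O)=O | starting material
18 | 1:1 salt of the (4aR,9bS)-amino enone (N4 ammonium) with the hydrogen di-p-toluoyltartrate | O=C1C=C[C@]23/C=C/C(=O)NCCCC[NH2+]CCCNC(=O)/C=C/c4ccc(c2c4)O[C@@H]3C1.Cc1ccc(cc1)C(=O)OC(C([O-])=O)C(OC(=O)c1ccc(C)cc1)C(O)=O | intermediate
19 | (4aR,9bS)-amino enone macrocycle, free base | O=C1C=C[C@]23/C=C/C(=O)NCCCCNCCCNC(=O)/C=C/c4ccc(c2c4)O[C@@H]3C1 | intermediate (not isolated)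
20 | target: (4aR,9bS)-3-oxo-1,2,3,4,4a,9b-hexahydrodibenzofuran whose C9b (E)-acryloyl arm is amide-bound to spermidine N8 and whose C8 (E)-acryloyl arm to N1, N4–H free | O=C1CC[C@]23/C=C/C(=O)NCCCCNCCCNC(=O)/C=C/c4ccc(c2c4)O[C@@H]3C1 | target

Total steps: 11.
Longest linear sequence: 10 steps (spermidine 5 to 20, steps 2–11); step 1 is a one-step side branch.

Steps most likely to fail

Step 7 (Proposed new method). The oxidized phenol may be attacked at an ortho carbon or at the side-chain carbon alpha to the amide instead of the para carbon. Phenoxyl radicals may also dimerize between molecules, or the weakly nucleophilic silyloxyarene may react too slowly, so that the cation is lost to solvent capture or over-oxidation.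

Fallback, known chemistry only: the tricycle is built without any phenol oxidation and the macrocycle is closed by amide formation. It sets out from spermidine 5 and comes back to the route at 16.
- The potassium anion of 1,4-dioxaspiro[4.5]decane-8-carbonitrile F1 (KN(SiMe3)2, toluene, 60 °C) displaces fluoride from 4-bromo-2-fluoroanisole F2 by nucleophilic aromatic substitution. This gives 8-(5-bromo-2-methoxyphenyl)-1,4-dioxaspiro[4.5]decane-8-carbonitrile F3, in which the quaternary carbon is already in place.
- Reduction with i-Bu2AlH (toluene, −78 → 0 °C) and mild aqueous acid gives 8-(5-bromo-2-methoxyphenyl)-1,4-dioxaspiro[4.5]decane-8-carbaldehyde F4.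
- Horner–Wadsworth–Emmons olefination (tert-butyl diethylphosphonoacetate, NaH, THF) gives tert-butyl (E)-3-[8-(5-bromo-2-methoxyphenyl)-1,4-dioxaspiro[4.5]decan-8-yl]acrylate F5.
- A Heck reaction with tert-butyl acrylate (Pd(OAc)2, P(o-tol)3, Et3N, DMF, 100 °C) gives the ketal bis(tert-butyl acrylate) F6.
- Ketal hydrolysis (pyridinium tosylate, aqueous acetone, 50 °C) gives the 4-aryl-4-vinylcyclohexanone bis(tert-butyl acrylate) F7.
- 2-Iodoxybenzoic acid (about 4 equiv, DMSO, 80 °C) dehydrogenates it twice to the 4-aryl-4-vinylcyclohexa-2,5-dienone bis(tert-butyl acrylate) F8.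
- BBr3 (CH2Cl2, −78 → 0 °C) cleaves the methyl ether and both tert-butyl esters; the freed phenol closes by oxa-Michael addition to the racemic cis-fused enone diacid F9.
- N-Hydroxysuccinimide and EDC·HCl convert it into the racemic bis(N-succinimidyl) ester F10.
- F10 and spermidine 5 are added slowly and simultaneously to a large volume of CH2Cl2, so that only the two primary amines are acylated. Both ring orientations form and are separated by chromatography: 16, and the racemic orientation isomer with the spermidine reversed F11. Compound 16 then continues with step 10.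

Step 10. The salt may fail to crystallize selectively, or the enone may equilibrate too slowly in the mother liquor, so that at best an ordinary half-yield resolution results.

Fallback: the deracemization is replaced by separation of a configurationally stable racemate. It sets out from racemic 16 and comes back at 20.
- Conjugate reduction of 16 with [(Ph3P)CuH]6 as in step 11 should give racemic 20, that is 20 together with the (4aS,9bR) enantiomer of 20 F12.
- This is resolved by preparative chromatography on a polysaccharide chiral stationary phase, or by classical fractional crystallization of a diastereomeric di-p-toluoyltartrate salt.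

Step 11. Enantiopurity may erode by retro-oxa-Michael opening while the free base is liberated and handled. The free secondary amine may interfere with the copper hydride, or hydride may be delivered to the acrylamide double bonds.

Fallback: the nitrogen is masked before the reduction. It sets out from salt 18 and comes back at 20.
- Two-phase treatment with Boc2O and NaHCO3 (CH2Cl2/H2O, 0 °C) traps the amine as it is released, giving the enantiopure (4aR,9bS)-N4-Boc enone macrocycle F13. No basic solution of the free amine is ever held.
- The neutral carbamate is reduced at the enone (Cu(OAc)2, 1,2-bis(diphenylphosphino)benzene, polymethylhydrosiloxane, t-BuOH, toluene, rt) to the (4aR,9bS)-N4-Boc ketone macrocycle F14.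
- TFA/CH2Cl2 then gives 20.

Further compounds
F1 | step 7 | 1,4-dioxaspiro[4.5]decane-8-carbonitrile (purchased) | N#CC1CCC2(CC1)OCCO2
F2 | step 7 | 4-bromo-2-fluoroanisole (purchased) | COc1ccc(Br)cc1F
F3 | step 7 | 8-(5-bromo-2-methoxyphenyl)-1,4-dioxaspiro[4.5]decane-8-carbonitrile | COc1ccc(Br)cc1C1(C#N)CCC2(CC1)OCCO2
F4 | step 7 | 8-(5-bromo-2-methoxyphenyl)-1,4-dioxaspiro[4.5]decane-8-carbaldehyde | COc1ccc(Br)cc1C1(C=O)CCC2(CC1)OCCO2
F5 | step 7 | tert-butyl (E)-3-[8-(5-bromo-2-methoxyphenyl)-1,4-dioxaspiro[4.5]decan-8-yl]acrylate | COc1ccc(Br)cc1C1(/C=C/C(=O)OC(C)(C)C)CCC2(CC1)OCCO2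
F6 | step 7 | ketal bis(tert-butyl acrylate): tert-butyl (E)-3-{3-[8-((E)-3-tert-butoxy-3-oxoprop-1-enyl)-1,4-dioxaspiro[4.5]decan-8-yl]-4-methoxyphenyl}acrylate | COc1ccc(/C=C/C(=O)OC(C)(C)C)cc1C1(/C=C/C(=O)OC(C)(C)C)CCC2(CC1)OCCO2
F7 | step 7 | 4-aryl-4-vinylcyclohexanone bis(tert-butyl acrylate) | COc1ccc(/C=C/C(=O)OC(C)(C)C)cc1C1(/C=C/C(=O)OC(C)(C)C)CCC(=O)CC1
F8 | step 7 | 4-aryl-4-vinylcyclohexa-2,5-dienone bis(tert-butyl acrylate) | COc1ccc(/C=C/C(=O)OC(C)(C)C)cc1C1(/C=C/C(=O)OC(C)(C)C)C=CC(=O)C=C1
F9 | step 7 | racemic cis-fused enone diacid: (E,E)-3,3'-(3-oxo-3,4,4a,9b-tetrahydrodibenzofuran-8,9b-diyl)diacrylic acid, (4aR,9bS) half shown | O=C1C=C[C@]2(/C=C/C(O)=O)c3cc(/C=C/C(O)=O)ccc3O[C@@H]2C1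
F10 | step 7 | racemic bis(N-succinimidyl) ester of F9, (4aR,9bS) half shown | O=C1C=C[C@]2(/C=C/C(=O)ON4C(=O)CCC4=O)c3cc(/C=C/C(=O)ON4C(=O)CCC4=O)ccc3O[C@@H]2C1
F11 | step 7 | racemic orientation isomer of 16 with the spermidine reversed (C9b arm on N1, C8 arm on N8), (4aR,9bS) half shown | O=C1C=C[C@]23/C=C/C(=O)NCCCNCCCCNC(=O)/C=C/c4ccc(c2c4)O[C@@H]3C1
F12 | step 10 | (4aS,9bR) enantiomer of 20, the other half of racemic 20 | O=C1CC[C@@]23/C=C/C(=O)NCCCCNCCCNC(=O)/C=C/c4ccc(c2c4)O[C@H]3C1
F13 | step 11 | (4aR,9bS)-N4-Boc enone macrocycle (single enantiomer of 15) | O=C1C=C[C@]23/C=C/C(=O)NCCCCN(C(=O)OC(C)(C)C)CCCNC(=O)/C=C/c4ccc(c2c4)O[C@@H]3C1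
F14 | step 11 | (4aR,9bS)-N4-Boc ketone macrocycle (N4-Boc derivative of 20) | O=C1CC[C@]23/C=C/C(=O)NCCCCN(C(=O)OC(C)(C)C)CCCNC(=O)/C=C/c4ccc(c2c4)O[C@@H]3C1
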